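**Retrosynthetic overview**
1. Target 7 ⇒ 5-O-(1,1-dimethylallyl) aryl ether 5 by O-desilylation and retro-[3,3]. The C6–prenyl bond is traced back to an O5–C bond, because O5 has only one free ortho carbon (C6; the other is the ring fusion C4a).
2. Ether 5 ⇒ chelated phenol 3 + tert-prenyl carbonate 4. This is the key bond, O5–C(tertiary), made by a new Pd-catalysed O-tert-prenylation of a hydrogen-bonded peri-hydroxy ketone.
3. Phenol 3 ⇒ genistein 1 by 7-O-methylation and 4'-O-silylation in one pot.
4. Ring order: no ring is built; rings A, C and B arrive intact in genistein.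

Assumption: the target has no stereocentre and no stereogenic double bond, so it is made as the single achiral compound drawn; carbonate 4 is taken as a purchasable reagent.

**Route**

Step 1
Reactants: 1 genistein (5,7-dihydroxy-3-(4-hydroxyphenyl)-4H-chromen-4-one)
Product: 3 4'-O-TIPS-prunetin (5-hydroxy-7-methoxy-3-[4-(triisopropylsilyloxy)phenyl]-4H-chromen-4-one), via prunetin 2 (not isolated)
Conditions: K2CO3 (1.0 equiv), MeI (1.05 equiv), DMF, 0 °C to rt; then imidazole (2.5 equiv), TIPSCl (1.3 equiv), rt
Reagents that add atoms: iodomethane, CI; chlorotriisopropylsilane, CC(C)[Si](Cl)(C(C)C)C(C)C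
Why: The 7-OH (para to the pyranone carbonyl, pKa about 7) is the most acidic phenol, so one equivalent of carbonate gives the 7-phenoxide for a site-selective Williamson methylation, after which the only non-chelated phenol left (4'-OH) is silylated while the hydrogen-bonded 5-OH stays free.

Step 2
Reactants: 3 4'-O-TIPS-prunetin; 4 tert-butyl 2-methylbut-3-en-2-yl carbonate
Product: 5 7-methoxy-5-[(2-methylbut-3-en-2-yl)oxy]-3-[4-(triisopropylsilyloxy)phenyl]-4H-chromen-4-one
Conditions: Pd(PPh3)4 (5 mol %), 4 (1.5 equiv, added over 1 h), THF, 0 °C, 3 h; cold filtration through Et3N-washed silica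
Reagents that add atoms: none
Why: Proposed new method: zerovalent-palladium-catalysed decarboxylative O-(1,1-dimethylallyl)ation of an intramolecularly hydrogen-bonded peri-hydroxy ketone, a class of phenol this reaction has not been shown on; oxidative addition of Pd(PPh3)4 to 4 gives [(η3-1,1-dimethylallyl)Pd(PPh3)2]+ with loss of CO2 and release of tert-butoxide, which is basic enough to break the O5–H···O=C4 hydrogen bond and deprotonate 3 (its only OH), and the phenoxide, ion-paired with the cationic allyl complex, attacks outer-sphere through its hard oxygen at the more substituted, more cationic allyl terminus under kinetic control at 0 °C to forge the O5–C(tertiary) bond (no stereocentre results); the closest known reaction type is the Tsuji–Trost-type branched O-tert-prenylation of non-chelated phenols with the same carbonate.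

Step 3
Reactants: 5 7-methoxy-5-[(2-methylbut-3-en-2-yl)oxy]-3-[4-(triisopropylsilyloxy)phenyl]-4H-chromen-4-one
Product: 7 gancaonin G (5-hydroxy-3-(4-hydroxyphenyl)-7-methoxy-6-(3-methylbut-2-en-1-yl)-4H-chromen-4-one), via 6-prenyl silyl ether 6 (not isolated)
Conditions: toluene, 100 °C, 3 h; then Bu4NF/AcOH (1:1, 1.5 equiv), THF, 0 °C to rt
Reagents that add atoms: none
Why: The aromatic Claisen ([3,3]-sigmatropic) rearrangement of the aryl 1,1-dimethylallyl ether can only end at C6, the single free ortho position of O5, and delivers the normal prenyl group with re-formation of the chelated 5-OH; buffered fluoride then cleaves the aryl silyl ether without touching the prenyl group, and no stereocentre is formed.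

**Compound list**
1 | genistein, 5,7-dihydroxy-3-(4-hydroxyphenyl)-4H-chromen-4-one | O=c1c(-c2ccc(O)cc2)coc2cc(O)cc(O)c12 | starting material
2 | prunetin, 5-hydroxy-3-(4-hydroxyphenyl)-7-methoxy-4H-chromen-4-one | COc1cc(O)c2c(c1)occ(-c1ccc(O)cc1)c2=O | intermediate
3 | 4'-O-TIPS-prunetin, 5-hydroxy-7-methoxy-3-[4-(triisopropylsilyloxy)phenyl]-4H-chromen-4-one | COc1cc(O)c2c(c1)occ(-c1ccc(O[Si](C(C)C)(C(C)C)C(C)C)cc1)c2=O | intermediate
4 | tert-butyl 2-methylbut-3-en-2-yl carbonate | C=CC(C)(C)OC(=O)OC(C)(C)C | starting material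
5 | 7-methoxy-5-[(2-methylbut-3-en-2-yl)oxy]-3-[4-(triisopropylsilyloxy)phenyl]-4H-chromen-4-one | COc1cc(OC(C)(C)C=C)c2c(c1)occ(-c1ccc(O[Si](C(C)C)(C(C)C)C(C)C)cc1)c2=O | intermediate
6 | 5-hydroxy-7-methoxy-6-(3-methylbut-2-en-1-yl)-3-[4-(triisopropylsilyloxy)phenyl]-4H-chromen-4-one | COc1cc2occ(-c3ccc(O[Si](C(C)C)(C(C)C)C(C)C)cc3)c(=O)c2c(O)c1CC=C(C)C | intermediate
7 | gancaonin G, 5-hydroxy-3-(4-hydroxyphenyl)-7-methoxy-6-(3-methylbut-2-en-1-yl)-4H-chromen-4-one (achiral) | COc1cc2occ(-c3ccc(O)cc3)c(=O)c2c(O)c1CC=C(C)C | target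

**Totals**
Total step count: 3
Longest linear sequence: 3 (1 → 3 → 5 → 7)

**Steps most likely to fail**

Step 2 (the proposed new step). The hindered phenoxide may attack slowly. The likely failures are the linear O-prenyl ether (after branched-to-linear equilibration), direct C-prenylation at C6 or C8, or consumption of 4 as isoprene. Fallback with known chemistry, setting out from 3 and coming back at 6: Mitsunobu O-allylation of the chelated 5-OH (allyl alcohol, PPh3, DIAD, THF) gives the 5-O-allyl ether F1. Thermal aromatic Claisen rearrangement (N,N-diethylaniline, 190 °C) gives the 6-allyl phenol F2. Olefin cross-metathesis with 2-methylbut-2-ene (second-generation Grubbs catalyst RuCl2(=CHPh)(PCy3)(H2IMes), CH2Cl2, 40 °C) converts allyl into prenyl and gives 6, which is desilylated with Bu4NF/AcOH as in the second half of step 3.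

Step 3. The tertiary allyl ether may fragment on heating (loss of isoprene back to 3), or the prenyl group may travel on by a Cope shift to C8. Fallback that replaces the O-to-C relay by a cross-coupling, setting out from 3 and coming back at 6: iodination ortho to the free 5-OH (BnMe3N+ ICl2−, CaCO3, CH2Cl2/MeOH, rt) gives the 6-iodide F3. An alpha-selective Suzuki–Miyaura coupling with prenylboronic acid pinacol ester (Pd(OAc)2, bulky biarylphosphine, K3PO4, THF/H2O, 40 °C) gives 6, which is then desilylated as in step 3.

Step 1. Mono-methylation may be incompletely selective (some 4'-O-methyl and 7,4'-di-O-methyl product), which lowers the yield and complicates purification of the one-pot product. Fallback that protects first and unmasks selectively, setting out from 1 and coming back at 3: silylation of both non-chelated phenols (TIPSCl, imidazole, DMF) gives the bis-silyl ether F4. The 7-O-silyl group is the more labile because its phenoxide is the better leaving group; cleaving it (K2CO3 (0.2 equiv), MeOH, 0 °C) gives the 7-phenol F5. Mitsunobu methylation (MeOH, PPh3, DIAD, THF) of the acidic 7-OH then gives 3.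

**Further compounds**
F1 | step 2 | 5-(allyloxy)-7-methoxy-3-[4-(triisopropylsilyloxy)phenyl]-4H-chromen-4-one | COc1cc(OCC=C)c2c(c1)occ(-c1ccc(O[Si](C(C)C)(C(C)C)C(C)C)cc1)c2=O
F2 | step 2 | 6-allyl-5-hydroxy-7-methoxy-3-[4-(triisopropylsilyloxy)phenyl]-4H-chromen-4-one | COc1cc2occ(-c3ccc(O[Si](C(C)C)(C(C)C)C(C)C)cc3)c(=O)c2c(O)c1CC=C
F3 | step 3 | 5-hydroxy-6-iodo-7-methoxy-3-[4-(triisopropylsilyloxy)phenyl]-4H-chromen-4-one | COc1cc2occ(-c3ccc(O[Si](C(C)C)(C(C)C)C(C)C)cc3)c(=O)c2c(O)c1I
F4 | step 1 | 5-hydroxy-7-(triisopropylsilyloxy)-3-[4-(triisopropylsilyloxy)phenyl]-4H-chromen-4-one | CC(C)[Si](Oc1ccc(cc1)-c1coc2cc(O[Si](C(C)C)(C(C)C)C(C)C)cc(O)c2c1=O)(C(C)C)C(C)C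
F5 | step 1 | 5,7-dihydroxy-3-[4-(triisopropylsilyloxy)phenyl]-4H-chromen-4-one | CC(C)[Si](Oc1ccc(cc1)-c1coc2cc(O)cc(O)c2c1=O)(C(C)C)C(C)C
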